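**Plan**

1. Positions follow labdane numbering: ring A = C1–C5 and C10, ring B = C5–C10, C11–C16 side chain on C9, C17 on C8, C20 on C10. Retrosynthesis: C17 aldehyde back to the primary alcohol; cut C12–C13 (B-alkyl Suzuki–Miyaura) and C11=C12 (Wittig) back to a formyl group on C9; add a C6=C7 double bond and cut C8–C9 and C5–C10 together (retro-Diels–Alder), which opens both rings to an acyclic (2E,8E,10E)-trienal.
2. Enabling feature: ring B is a six-membered ring in which C8–C9 and C5–C10 flank C9–C10, so with C6=C7 it is the [4+2] adduct of diene C5=C6–C7=C8 and dienophile C9=C10. C11 on C9 can be a formyl activating group, the C1–C4 chain is a four-atom tether that becomes ring A, and C20, C11 and C17, all cis on ring B, are the signature of an endo adduct of an E-dienophile with an E,E-diene.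
3. Chain cuts: C9=C10 (alkyne carboalumination), C5=C6 (vinylogous Horner–Wadsworth–Emmons), C3–C4 (reverse prenylation of pent-4-ynal).
4. Forward: the chain is built linearly (C3–C4, then C5 to C17, then C9=C10–C11), both rings arise in one step, the side chain C12–C16 is then coupled on, and C17 is oxidised last.
5. Stereochemistry: C3 from a reagent-controlled allylboration; C5, C8, C9 and C10 from the cycloaddition (alkene geometries, endo mode, C3 silyl ether equatorial on the chair-like tether); the 13Z alkene from a (Z)-iodoenoate coupled with retention.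

Key step: step 10

Assumption: the γ,γ-dimethylallylborane carrying isopinocampheyl groups from (+)-α-pinene attacks the Si face of the aldehyde, as the parent allyl reagent does; if the sense were opposite, the borane from (−)-α-pinene would be used with no other change.

**Route**

Step 1
Reactants: 1 pent-4-yn-1-ol
Product: 2 pent-4-ynal
Conditions: (COCl)2, DMSO, CH2Cl2, −78 °C; Et3N, −78 → 0 °C; used as a dried solution
Reagents that add atoms: none
Why: Swern oxidation should stop cleanly at the volatile aldehyde and leave the terminal alkyne untouched; no stereocentre is involved.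

Step 2
Reactants: 2 pent-4-ynal
Product: 4 (4R)-3,3-dimethyloct-1-en-7-yn-4-ol, via borinate ester 3 (not isolated)
Conditions: (−)-Ipc2BH [from (+)-α-pinene, BH3·SMe2], 3-methylbuta-1,2-diene, THF, −25 °C; then 2, Et2O, −78 °C; NaOH, H2O2, 0 °C → rt
Reagents that add atoms: 3-methylbuta-1,2-diene CC(C)=C=C
Why: Brown asymmetric allylboration (reverse prenylation): the γ,γ-dimethylallylborane adds through a closed chair transition state with allylic transposition, so the new bond is made at the tertiary carbon (C4 with both methyl groups), and the isopinocampheyl groups should direct attack to the Si face of the aldehyde to give the (R)-carbinol (C3).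

Step 3
Reactants: 4 (4R)-3,3-dimethyloct-1-en-7-yn-4-ol
Product: 5 tert-butyl{[(4R)-3,3-dimethyloct-1-en-7-yn-4-yl]oxy}dimethylsilane
Conditions: TBSOTf, 2,6-lutidine, CH2Cl2, −78 → 0 °C
Reagents that add atoms: tert-butyldimethylsilyl triflate CC(C)(C)[Si](C)(C)OS(=O)(=O)C(F)(F)F
Why: Silylation with the silyl triflate should protect the hindered secondary alcohol next to the quaternary carbon without touching C3.

Step 4
Reactants: 5 tert-butyl{[(4R)-3,3-dimethyloct-1-en-7-yn-4-yl]oxy}dimethylsilane
Product: 7 (3R)-3-[(tert-butyldimethylsilyl)oxy]-2,2-dimethylhept-6-ynal, via ozonide 6 (not isolated)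
Conditions: O3, CH2Cl2, −78 °C (stopped when the alkene is consumed); PPh3, −78 °C → rt
Reagents that add atoms: ozone [O-][O+]=O
Why: Ozonolysis with reductive work-up should cleave the vinyl group much faster than the terminal alkyne and give an aldehyde without α-hydrogen that can neither enolise nor eliminate.

Step 5
Reactants: 7 (3R)-3-[(tert-butyldimethylsilyl)oxy]-2,2-dimethylhept-6-ynal
Product: 8 ethyl (2E,4E,7R)-7-[(tert-butyldimethylsilyl)oxy]-6,6-dimethylundeca-2,4-dien-10-ynoate
Conditions: triethyl 4-phosphonocrotonate, LiN(SiMe3)2, THF, −78 °C → rt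
Reagents that add atoms: triethyl (2E)-4-phosphonocrotonate CCOC(=O)/C=C/CP(=O)(OCC)OCC
Why: Vinylogous Horner–Wadsworth–Emmons olefination of the α-quaternary aldehyde with the stabilised phosphonate anion should give the new C5=C6 bond E and keep the crotonate double bond E.

Step 6
Reactants: 8 ethyl (2E,4E,7R)-7-[(tert-butyldimethylsilyl)oxy]-6,6-dimethylundeca-2,4-dien-10-ynoate
Product: 9 (2E,4E,7R)-7-[(tert-butyldimethylsilyl)oxy]-6,6-dimethylundeca-2,4-dien-10-yn-1-ol
Conditions: i-Bu2AlH, CH2Cl2, −78 °C; aq. KNaC4H4O6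
Reagents that add atoms: none
Why: 1,2-Reduction of the dienoate with the aluminium hydride at low temperature should give the dienol and leave the alkyne, the diene geometry and the silyl ether untouched.

Step 7
Reactants: 9 (2E,4E,7R)-7-[(tert-butyldimethylsilyl)oxy]-6,6-dimethylundeca-2,4-dien-10-yn-1-ol
Product: 10 tert-butyl{[(2E,4E,7R)-7-[(tert-butyldimethylsilyl)oxy]-6,6-dimethylundeca-2,4-dien-10-yn-1-yl]oxy}dimethylsilane
Conditions: TBSCl, imidazole, CH2Cl2, 0 °C → rt
Reagents that add atoms: tert-butyldimethylsilyl chloride CC(C)(C)[Si](C)(C)Cl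
Why: Standard silylation of the primary dienylic alcohol masks C17–OH through the Lewis-acid and organometallic steps.

Step 8
Reactants: 10 tert-butyl{[(2E,4E,7R)-7-[(tert-butyldimethylsilyl)oxy]-6,6-dimethylundeca-2,4-dien-10-yn-1-yl]oxy}dimethylsilane
Product: 12 (2E,6R,8E,10E)-6,12-bis[(tert-butyldimethylsilyl)oxy]-3,7,7-trimethyldodeca-2,8,10-trien-1-ol, via alkenylalane 11 (not isolated)
Conditions: Me3Al, Cp2ZrCl2 (cat.), CH2Cl2, 0 °C → rt; then THF, n-BuLi, −78 °C; (CH2O)n, −78 °C → rt; aq. KNaC4H4O6
Reagents that add atoms: trimethylaluminium C[Al](C)C; formaldehyde (from paraformaldehyde) C=O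
Why: Negishi carboalumination adds methyl and aluminium syn across the terminal alkyne with aluminium at the terminus, and hydroxymethylation of the derived alanate with retention should give the (E)-trisubstituted allylic alcohol (C9=C10 carrying C20) while the internal diene stays inert.

Step 9
Reactants: 12 (2E,6R,8E,10E)-6,12-bis[(tert-butyldimethylsilyl)oxy]-3,7,7-trimethyldodeca-2,8,10-trien-1-ol
Product: 13 (2E,6R,8E,10E)-6,12-bis[(tert-butyldimethylsilyl)oxy]-3,7,7-trimethyldodeca-2,8,10-trienal
Conditions: MnO2 (activated, excess), CH2Cl2, rt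
Reagents that add atoms: none
Why: Allylic oxidation with MnO2 should give the (E)-enal under neutral conditions without E/Z drift or loss of the silyl ethers.

Step 10
Reactants: 13 (2E,6R,8E,10E)-6,12-bis[(tert-butyldimethylsilyl)oxy]-3,7,7-trimethyldodeca-2,8,10-trienal
Product: 14 (1R,2R,4aS,6R,8aR)-6-[(tert-butyldimethylsilyl)oxy]-2-{[(tert-butyldimethylsilyl)oxy]methyl}-5,5,8a-trimethyl-1,2,4a,5,6,7,8,8a-octahydronaphthalene-1-carbaldehyde
Conditions: Me2AlCl (1.5 equiv), CH2Cl2, −78 → −20 °C; aq. NaHCO3
Reagents that add atoms: none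
Why: Me2AlCl binds the formyl oxygen and lowers the LUMO of the C9=C10 dienophile, which adds suprafacially across C5 and C8 of the s-cis (E,E)-diene in a concerted but asynchronous [4+2] cycloaddition with the C5–C10 bond running ahead; the closest known reaction type is the Lewis-acid-promoted intramolecular Diels–Alder reaction of (2E,8E,10E)-trienals to trans-fused octalins. Ring A closes as a six-membered carbocycle in the fused mode through the four-carbon C1–C4 tether in a chair-like array (the gem-dimethyl group at C4 helps the folding), and ring B is the new cyclohexene made from the four diene carbons and the two dienophile carbons. The C9/C10 relationship (C11 cis to C20) follows from the E geometry of the dienophile, the C5/C8 relationship (H-5 cis to H-8) from the E,E geometry of the diene, and the link between the two pairs (C11 cis to C17, trans ring fusion) from the endo position of the aluminium-bound formyl group with the tether anti. The absolute sense comes from C3, whose silyloxy group should sit equatorial on the chair-like tether, so that the diene face that places C20 cis to the C3 oxygen is used. The step needs endo over exo selectivity (exo would give the cis-fused octalin) and one diene face over the other; the first should be secured by Lewis-acid complexation, which strengthens the endo preference of the carbonyl group, the second by the equatorial preference of the bulky silyl ether, and the regiochemistry is fixed by the tether.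

Step 11
Reactants: 14 (1R,2R,4aS,6R,8aR)-6-[(tert-butyldimethylsilyl)oxy]-2-{[(tert-butyldimethylsilyl)oxy]methyl}-5,5,8a-trimethyl-1,2,4a,5,6,7,8,8a-octahydronaphthalene-1-carbaldehyde
Product: 15 (1R,2R,4aS,6R,8aR)-6-[(tert-butyldimethylsilyl)oxy]-2-{[(tert-butyldimethylsilyl)oxy]methyl}-5,5,8a-trimethyldecahydronaphthalene-1-carbaldehyde
Conditions: H2 (1 atm), 5% Pt/C, EtOAc, rt
Reagents that add atoms: none
Why: Heterogeneous catalytic hydrogenation should saturate the cis-disubstituted C6=C7 bond without creating a stereocentre, platinum being chosen over palladium to limit double-bond migration toward C5 or C8, and the aldehyde should survive at one atmosphere in ethyl acetate.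

Step 12
Reactants: 15 (1R,2R,4aS,6R,8aR)-6-[(tert-butyldimethylsilyl)oxy]-2-{[(tert-butyldimethylsilyl)oxy]methyl}-5,5,8a-trimethyldecahydronaphthalene-1-carbaldehyde
Product: 16 tert-butyl{[(1R,2R,4aS,6R,8aS)-6-[(tert-butyldimethylsilyl)oxy]-1-ethenyl-5,5,8a-trimethyldecahydronaphthalen-2-yl]methoxy}dimethylsilane
Conditions: Ph3PCH3Br, KN(SiMe3)2, THF, 0 °C; then 15, −78 → 0 °C
Reagents that add atoms: methyltriphenylphosphonium bromide C[P+](c1ccccc1)(c1ccccc1)c1ccccc1.[Br-]
Why: Wittig methylenation with the non-stabilised ylide at low temperature should be faster than enolisation of the aldehyde, so C9 keeps its configuration while C11=C12 is formed.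

Step 13
Reactants: 17 methyl but-2-ynoate
Product: 18 methyl (2Z)-3-iodobut-2-enoate
Conditions: NaI, AcOH, 110 °C
Reagents that add atoms: sodium iodide [Na+].[I-]
Why: Conjugate anti-addition of HI to the ynoate should give the (Z)-β-iodoenoate with iodine cis to the ester.

Step 14
Reactants: 16 tert-butyl{[(1R,2R,4aS,6R,8aS)-6-[(tert-butyldimethylsilyl)oxy]-1-ethenyl-5,5,8a-trimethyldecahydronaphthalen-2-yl]methoxy}dimethylsilane; 18 methyl (2Z)-3-iodobut-2-enoate
Product: 20 methyl (2Z)-5-[(1R,2R,4aS,6R,8aS)-6-[(tert-butyldimethylsilyl)oxy]-2-{[(tert-butyldimethylsilyl)oxy]methyl}-5,5,8a-trimethyldecahydronaphthalen-1-yl]-3-methylpent-2-enoate, via alkylborane 19 (not isolated)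
Conditions: 9-BBN-H, THF, rt → 50 °C; then 18, Pd(dppf)Cl2 (5 mol%), AsPh3, Cs2CO3, DMF/H2O, rt
Reagents that add atoms: none
Why: Anti-Markovnikov hydroboration places boron on C12, and B-alkyl Suzuki–Miyaura coupling proceeds with retention at the alkenyl iodide, so the C12–C13 bond should form with the chain cis to the ester (13Z).

Step 15
Reactants: 20 methyl (2Z)-5-[(1R,2R,4aS,6R,8aS)-6-[(tert-butyldimethylsilyl)oxy]-2-{[(tert-butyldimethylsilyl)oxy]methyl}-5,5,8a-trimethyldecahydronaphthalen-1-yl]-3-methylpent-2-enoate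
Product: 21 methyl (2Z)-5-[(1R,2R,4aS,6R,8aS)-6-hydroxy-2-(hydroxymethyl)-5,5,8a-trimethyldecahydronaphthalen-1-yl]-3-methylpent-2-enoate
Conditions: HF (48% aq.), MeCN/THF, 0 °C → rt
Reagents that add atoms: none
Why: Acidic fluoride desilylation should remove both silyl ethers, including the hindered one at C3, without touching the methyl ester or the Z-enoate.

Step 16
Reactants: 21 methyl (2Z)-5-[(1R,2R,4aS,6R,8aS)-6-hydroxy-2-(hydroxymethyl)-5,5,8a-trimethyldecahydronaphthalen-1-yl]-3-methylpent-2-enoate
Product: 22 methyl (2Z)-5-[(1R,2R,4aS,6R,8aS)-2-formyl-6-hydroxy-5,5,8a-trimethyldecahydronaphthalen-1-yl]-3-methylpent-2-enoate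
Conditions: TEMPO (10 mol%), PhI(OAc)2, CH2Cl2, rt
Reagents that add atoms: none
Why: Oxoammonium (TEMPO) oxidation takes primary alcohols much faster than the hindered secondary C3 alcohol and runs close to neutral, so the axial, epimerisable C8 aldehyde should be formed last and kept.

**Compound list**

1 | pent-4-yn-1-ol | C#CCCCO | starting material
2 | pent-4-ynal | C#CCCC=O | intermediate
3 | (4R)-3,3-dimethyloct-1-en-7-yn-4-yl bis(isopinocampheyl)borinate (isopinocampheyl groups from (+)-α-pinene) | C#CCC[C@@H](OB([C@@H]1C[C@@H]2C[C@H]([C@H]1C)C2(C)C)[C@@H]1C[C@@H]2C[C@H]([C@H]1C)C2(C)C)C(C)(C)C=C | intermediate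
4 | (4R)-3,3-dimethyloct-1-en-7-yn-4-ol | C#CCC[C@@H](O)C(C)(C)C=C | intermediate
5 | tert-butyl{[(4R)-3,3-dimethyloct-1-en-7-yn-4-yl]oxy}dimethylsilane | C#CCC[C@@H](O[Si](C)(C)C(C)(C)C)C(C)(C)C=C | intermediate
6 | ozonide of 5 (1,2,4-trioxolane at the former vinyl group, mixture at the ring carbon) | C#CCC[C@@H](O[Si](C)(C)C(C)(C)C)C(C)(C)C1OCOO1 | intermediate
7 | (3R)-3-[(tert-butyldimethylsilyl)oxy]-2,2-dimethylhept-6-ynal | C#CCC[C@@H](O[Si](C)(C)C(C)(C)C)C(C)(C)C=O | intermediate
8 | ethyl (2E,4E,7R)-7-[(tert-butyldimethylsilyl)oxy]-6,6-dimethylundeca-2,4-dien-10-ynoate | C#CCC[C@@H](O[Si](C)(C)C(C)(C)C)C(C)(C)/C=C/C=C/C(=O)OCC | intermediate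
9 | (2E,4E,7R)-7-[(tert-butyldimethylsilyl)oxy]-6,6-dimethylundeca-2,4-dien-10-yn-1-ol | C#CCC[C@@H](O[Si](C)(C)C(C)(C)C)C(C)(C)/C=C/C=C/CO | intermediate
10 | tert-butyl{[(2E,4E,7R)-7-[(tert-butyldimethylsilyl)oxy]-6,6-dimethylundeca-2,4-dien-10-yn-1-yl]oxy}dimethylsilane | C#CCC[C@@H](O[Si](C)(C)C(C)(C)C)C(C)(C)/C=C/C=C/CO[Si](C)(C)C(C)(C)C | intermediate
11 | (E)-alkenyl(dimethyl)alane from methylalumination of 10 (aluminium on the terminal carbon, cis to the new methyl) | C[Al](C)/C=C(\C)CC[C@@H](O[Si](C)(C)C(C)(C)C)C(C)(C)/C=C/C=C/CO[Si](C)(C)C(C)(C)C | intermediate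
12 | (2E,6R,8E,10E)-6,12-bis[(tert-butyldimethylsilyl)oxy]-3,7,7-trimethyldodeca-2,8,10-trien-1-ol | OC/C=C(\C)CC[C@@H](O[Si](C)(C)C(C)(C)C)C(C)(C)/C=C/C=C/CO[Si](C)(C)C(C)(C)C | intermediate
13 | (2E,6R,8E,10E)-6,12-bis[(tert-butyldimethylsilyl)oxy]-3,7,7-trimethyldodeca-2,8,10-trienal | O=C/C=C(\C)CC[C@@H](O[Si](C)(C)C(C)(C)C)C(C)(C)/C=C/C=C/CO[Si](C)(C)C(C)(C)C | intermediate
14 | (1R,2R,4aS,6R,8aR)-6-[(tert-butyldimethylsilyl)oxy]-2-{[(tert-butyldimethylsilyl)oxy]methyl}-5,5,8a-trimethyl-1,2,4a,5,6,7,8,8a-octahydronaphthalene-1-carbaldehyde (trans-fused; CHO, CH2OTBS, 8a-CH3 and 6-OTBS on one face, H-4a on the other) | O=C[C@@H]1[C@H](CO[Si](C)(C)C(C)(C)C)C=C[C@@H]2C(C)(C)[C@H](O[Si](C)(C)C(C)(C)C)CC[C@@]12C | intermediate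
15 | (1R,2R,4aS,6R,8aR)-6-[(tert-butyldimethylsilyl)oxy]-2-{[(tert-butyldimethylsilyl)oxy]methyl}-5,5,8a-trimethyldecahydronaphthalene-1-carbaldehyde | O=C[C@@H]1[C@H](CO[Si](C)(C)C(C)(C)C)CC[C@@H]2C(C)(C)[C@H](O[Si](C)(C)C(C)(C)C)CC[C@@]12C | intermediate
16 | tert-butyl{[(1R,2R,4aS,6R,8aS)-6-[(tert-butyldimethylsilyl)oxy]-1-ethenyl-5,5,8a-trimethyldecahydronaphthalen-2-yl]methoxy}dimethylsilane | C=C[C@@H]1[C@H](CO[Si](C)(C)C(C)(C)C)CC[C@@H]2C(C)(C)[C@H](O[Si](C)(C)C(C)(C)C)CC[C@@]12C | intermediate
17 | methyl but-2-ynoate | CC#CC(=O)OC | starting material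
18 | methyl (2Z)-3-iodobut-2-enoate | COC(=O)/C=C(/C)I | intermediate
19 | B-alkyl-9-borabicyclo[3.3.1]nonane from hydroboration of 16 (boron on C12) | C1CC2CCCC(C1)B2CC[C@@H]1[C@H](CO[Si](C)(C)C(C)(C)C)CC[C@@H]2C(C)(C)[C@H](O[Si](C)(C)C(C)(C)C)CC[C@@]12C | intermediate
20 | methyl (2Z)-5-[(1R,2R,4aS,6R,8aS)-6-[(tert-butyldimethylsilyl)oxy]-2-{[(tert-butyldimethylsilyl)oxy]methyl}-5,5,8a-trimethyldecahydronaphthalen-1-yl]-3-methylpent-2-enoate | COC(=O)/C=C(/C)CC[C@@H]1[C@H](CO[Si](C)(C)C(C)(C)C)CC[C@@H]2C(C)(C)[C@H](O[Si](C)(C)C(C)(C)C)CC[C@@]12C | intermediate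
21 | methyl (2Z)-5-[(1R,2R,4aS,6R,8aS)-6-hydroxy-2-(hydroxymethyl)-5,5,8a-trimethyldecahydronaphthalen-1-yl]-3-methylpent-2-enoate | COC(=O)/C=C(/C)CC[C@@H]1[C@H](CO)CC[C@@H]2C(C)(C)[C@H](O)CC[C@@]12C | intermediate
22 | methyl (2Z)-5-[(1R,2R,4aS,6R,8aS)-2-formyl-6-hydroxy-5,5,8a-trimethyldecahydronaphthalen-1-yl]-3-methylpent-2-enoate (CNP0188570.2) | COC(=O)/C=C(/C)CC[C@@H]1[C@H](C=O)CC[C@@H]2C(C)(C)[C@H](O)CC[C@@]12C | target

**Count**

Total steps: 16. Longest linear sequence: 15 (steps 1–12 and 14–16, from pent-4-yn-1-ol); step 13 is a one-step side branch.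

**Steps most likely to fail**

Step 10. The β,β-disubstituted enal may add too slowly to the neopentylic diene terminus, so that Lewis-acid ionisation of the dienylic silyl ether or leakage through the exo (cis-fused) mode competes; the facial bias from the C3 silyl ether may also be incomplete. The fallback forms the same two bonds transannularly, with a temporary lactone ring tying the C17 oxygen to C11, and needs no Lewis acid. It sets out from dienol 9. Negishi carboalumination as in step 8 but with CO2 as the electrophile (Me3Al, Cp2ZrCl2, CH2Cl2; n-BuLi; CO2) would give the hydroxy acid F1. Shiina macrolactonisation (2-methyl-6-nitrobenzoic anhydride, DMAP, toluene, high dilution) would give the all-E 13-membered macrolactone F2. Heating in toluene, if the reaction does not already occur during lactonisation, should bring about the transannular Diels–Alder reaction to the tricyclic lactone F3; the three-atom lactone bridge forces C11 and C17 cis and with it the trans ring fusion. Hydrogenation (H2, Pt/C, EtOAc) would give the saturated lactone F4, i-Bu2AlH at −78 °C the lactol F5, and Wittig methylenation (Ph3PCH3Br, KN(SiMe3)2, excess) would open it to the hydroxy alkene F6. Silylation (TBSCl, imidazole) then gives 16, where the route is rejoined.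

Step 14. Hydroboration of the hindered vinyl group next to the quaternary carbon may be sluggish, and the coupling may suffer from slow transmetallation, protodeboronation or Z to E drift of the iodoenoate under base. The fallback builds the side chain by olefination and enol-triflate methylation and sets out from aldehyde 15. Horner–Wadsworth–Emmons reaction with the dianion of methyl 4-(diethoxyphosphoryl)-3-oxobutanoate (NaH, then n-BuLi, THF) would give the (E)-unsaturated β-keto ester F7. Hydrogenation (H2, Pd/C, EtOAc) would give the saturated β-keto ester F8. Triflation under non-chelating conditions (Tf2O, aqueous Me4NOH, hexane/toluene, 0 °C) should give the (E)-enol triflate F9, with the triflate trans to the ester. Negishi coupling (MeZnCl, Pd(PPh3)4, THF) replaces the triflate by methyl with retention and gives 20, where the route is rejoined.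

Step 16. The oxidation may be slow at the hindered axial primary alcohol, may spill over to the secondary C3 alcohol, or the axial C8 aldehyde may epimerise during reaction or isolation. The fallback tells the two alcohols apart through their silyl ethers and sets out from 20. Acid methanolysis (camphorsulfonic acid, MeOH/CH2Cl2, 0 °C) should remove only the primary silyl group and give the alcohol F10. Dess–Martin oxidation (NaHCO3, CH2Cl2) would give the silyloxy aldehyde F11. Buffered HF·pyridine in THF/pyridine then removes the C3 silyl group and gives 22.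

**Further compounds**

F1 | step 10 | (2E,6R,8E,10E)-6-[(tert-butyldimethylsilyl)oxy]-12-hydroxy-3,7,7-trimethyldodeca-2,8,10-trienoic acid | OC(=O)/C=C(\C)CC[C@@H](O[Si](C)(C)C(C)(C)C)C(C)(C)/C=C/C=C/CO
F2 | step 10 | all-E 13-membered macrolactone of F1 (C17–O–C11 ester) | O=C1/C=C(\C)CC[C@@H](O[Si](C)(C)C(C)(C)C)C(C)(C)/C=C/C=C/CO1
F3 | step 10 | tricyclic lactone from the transannular cycloaddition (rings A/B trans-fused, γ-lactone cis-fused across C8–C9, C6=C7 alkene, 3-OTBS) | O=C3[C@@H]1[C@H](CO3)C=C[C@@H]2C(C)(C)[C@H](O[Si](C)(C)C(C)(C)C)CC[C@@]12C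
F4 | step 10 | saturated tricyclic lactone (F3 without the C6=C7 double bond) | O=C3[C@@H]1[C@H](CO3)CC[C@@H]2C(C)(C)[C@H](O[Si](C)(C)C(C)(C)C)CC[C@@]12C
F5 | step 10 | lactol from F4 (anomeric mixture at C11) | OC3[C@@H]1[C@H](CO3)CC[C@@H]2C(C)(C)[C@H](O[Si](C)(C)C(C)(C)C)CC[C@@]12C
F6 | step 10 | hydroxy alkene (9-ethenyl, 8-hydroxymethyl, 3-OTBS decalin; 16 without the primary silyl group) | C=C[C@@H]1[C@H](CO)CC[C@@H]2C(C)(C)[C@H](O[Si](C)(C)C(C)(C)C)CC[C@@]12C
F7 | step 14 | methyl (4E)-3-oxopent-4-enoate carrying the bis-silylated decalin of 15 at C5 | COC(=O)CC(=O)/C=C/[C@@H]1[C@H](CO[Si](C)(C)C(C)(C)C)CC[C@@H]2C(C)(C)[C@H](O[Si](C)(C)C(C)(C)C)CC[C@@]12C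
F8 | step 14 | saturated β-keto ester (methyl 3-oxopentanoate carrying the same decalin at C5) | COC(=O)CC(=O)CC[C@@H]1[C@H](CO[Si](C)(C)C(C)(C)C)CC[C@@H]2C(C)(C)[C@H](O[Si](C)(C)C(C)(C)C)CC[C@@]12C
F9 | step 14 | (E)-enol triflate of F8 (triflate trans to the ester) | COC(=O)/C=C(/OS(=O)(=O)C(F)(F)F)CC[C@@H]1[C@H](CO[Si](C)(C)C(C)(C)C)CC[C@@H]2C(C)(C)[C@H](O[Si](C)(C)C(C)(C)C)CC[C@@]12C
F10 | step 16 | primary alcohol with the C3 silyl ether kept (20 without the primary silyl group) | COC(=O)/C=C(/C)CC[C@@H]1[C@H](CO)CC[C@@H]2C(C)(C)[C@H](O[Si](C)(C)C(C)(C)C)CC[C@@]12C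
F11 | step 16 | C3 silyl ether of the target aldehyde | COC(=O)/C=C(/C)CC[C@@H]1[C@H](C=O)CC[C@@H]2C(C)(C)[C@H](O[Si](C)(C)C(C)(C)C)CC[C@@]12C
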